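We decide to reckon this flask from the level at which its target stalls and to leave the substrate curve aside.

| setting | winter | summer | flask |
|---|---|---|---|
| substrate | 0.50 M | 0.50 M | 0.50 M |
| gas phase | 37 mM (held) | 37 mM (held) | 37 mM (held) |
| catalyst | 0.2 mol% | 0.2 mol% | 0.2 mol% |
| added ligand | 1.4 mM | 3.2 mM | 2.1 mM |
| remark | run made earlier | run made earlier |  |
| time |  |  | 10 min |

| run | time / min | target / % | substrate / % |
|---|---|---|---|
| winter | 0.667 | 4.1 | 97.6 |
| winter | 1.00 | 4.2 | 94.2 |
| winter | 2.00 | 8.9 | 84.0 |
| winter | 3.00 | 10.2 | 77.3 |
| winter | 5.00 | 13.6 | 60.3 |
| winter | 8.00 | 15.1 | 41.3 |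
| summer | 0.500 | 0 | 99.2 |
| summer | 1.50 | 2.7 | 95.5 |
| summer | 3.00 | 5.4 | 86.8 |
| summer | 4.00 | 6.3 | 81.0 |
| summer | 6.00 | 9.1 | 69.9 |
| summer | 8.00 | 9.1 | 63.3 |

(readings scatter by 1 percentage point)

- amount of target at 10 min, in percent of the substrate charged
- concentration of dissolved gas in solution at 10 min, in percent of saturation

- the earlier runs were read with a standard deviation of 1 percentage point
- at the start none of the gas phase is in solution

In both earlier runs the substrate keeps falling while the target flattens, which we read as an intermediate made and used up together (a quasi-steady state), so we take the last target reading of each run as its stalling level and work with the reciprocal of that fraction of the charge, which reads 6.62 in the winter run and 11.0 in the summer run. We suppose that added ligand raises this reciprocal along a straight line, and we call its rise per unit of added ligand the ligand drag, 2.43 mM⁻¹, though two runs make a line without testing it. The 2.1 mM of added ligand in the flask then gives a reciprocal of 8.32, and so a first answer of 12.0 %. The weak link is that this answer rests on readings at 8.00 min while the flask is asked at 10 min, so we put it back in and ask what rise remains: the winter target gained 1.5 percentage points over its last two readings and the summer target 0 points, while a difference of two readings scatters by 1.4 points, so we add nothing and commit to 12.0 % for the flask, with no figure of our own for the gas.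

The forecast, made from the same runs, gives 13 % of target (10.5 % to 15.5 %), on the ground that “early selectivity is about 0.6, then it plateaus”, and 73 % of saturation (60 % to 85 %); its target stands above ours.

The flask gives 11.9 % of target and 94.4 % of saturation, the gas above the forecast's range.

    gas phase ⇌ dissolved gas, rate k1*(csat - [dissolved gas]) (kL = 0.0921 s⁻¹)
    catalyst + added ligand ⇌ idle complex, settled at all times (K = 1410 M⁻¹)
    substrate + dissolved gas + catalyst → catalyst + target (k = 76.6 M⁻² s⁻¹)
    substrate + target → side product (k = 0.0136 M⁻¹ s⁻¹)

At 10.0 min the flask makes its target, each step taken net, 1.09 times faster than it uses it up. From the flask's reciprocal, 8.40, the ligand drag steps to the neighbour flask with 1.30 mM of added ligand and gives 15.5 % of target, and that neighbour holds 16.4 %.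

The runs are simulated from invented constants; the scatter is artificial.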